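## Retrosynthetic overview

1. Target ⇒ C25 ε-apo-12′-carotenal + C5 formyl ylide (Wittig, C11′=C12′); C25 aldehyde ⇒ ε-C15 phosphonium salt + symmetrical C10-dialdehyde (Wittig, C11=C12).
2. C15 salt ⇒ (3S,6R)-3-hydroxy-α-ionone (vinyl Grignard, then PPh3·HBr) ⇒ bridged lactol, a masked cis-3-hydroxy-α-cyclocitral (Wittig, C7=C8).
3. Key disconnection: the C1–C6 bond of the ε-ring, closed as the cyclase does it (C1 carbocation + C5=C6 π-bond, then loss of H-4). The substrate already carries the C3 oxygen and C7 tied together as an unsaturated δ-lactone, so only the 3,6-cis ring can close and the C3 centre dictates C6.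
4. Lactone ⇒ Ru-catalysed asymmetric hydrogenation of a 2-pyranone ⇒ 4,6-dimethyl-2-pyranone + acetone (lateral aldol).
5. Ring order: the δ-lactone (bought as the pyranone, used only as a tether, opened in step 5) is present first; the carbocyclic ε-ring, the only ring of the target, is formed in the cation–olefin step.

Assumption: the target is (3S,6R)-3-hydroxy-8′-apo-ε-caroten-8′-al, all-E, with 3-OH and the C6 chain cis (carotenoid numbering: C1 = CMe2, C3 = CHOH, C5 = C–Me, C6 = CH bearing the chain); the C10-dialdehyde is taken as a commercial industrial intermediate.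

## Route

Step 1
Reactants: 1 4,6-dimethyl-2H-pyran-2-one; 2 acetone
Product: 4 6-(2-hydroxy-2-methylpropyl)-4-methyl-2H-pyran-2-one, via 6-lithiomethyl-4-methyl-2-pyranone 3 (not isolated)
Conditions: LiHMDS (1.05 equiv), THF, −78 °C, 30 min; acetone (1.5 equiv), −78 °C, 1 h; AcOH quench at −78 °C
Reagents that add atoms: acetone (2), CC(C)=O
Why: Lateral (vinylogous) metalation–aldol addition: the 6-methyl group is the ε-position whose anion is delocalised through the whole pyranone as a linear trienolate (the 4-methyl gives only a cross-conjugated dienolate), and this type of 6-methyl-2-pyranone anion adds to ketones through its exocyclic carbon; no stereocentre is formed.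

Step 2
Reactants: 4 6-(2-hydroxy-2-methylpropyl)-4-methyl-2H-pyran-2-one
Product: 5 (6R)-6-(2-hydroxy-2-methylpropyl)-4-methyl-5,6-dihydro-2H-pyran-2-one
Conditions: H2 (60 bar), [Ru(OAc)2(MeO-BIPHEP)] (0.5 mol%, as the enantiomer that leads to the 6R lactone), HBF4·OEt2 (1 mol%), i-PrOH/CH2Cl2, 60 °C
Reagents that add atoms: none
Why: Ru/atropisomeric-diphosphine asymmetric hydrogenation of a 2-pyranone, which reduces only the C5=C6 enol-ester bond and leaves the conjugated C3=C4 bond (established for 4,6-dimethyl-2-pyranone at high ee), so the ligand-controlled facial delivery of H2 sets the C6 carbinol centre as R (this is C3 of the target); the first run settles the choice of ligand enantiomer.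

Step 3
Reactants: 5 (6R)-6-(2-hydroxy-2-methylpropyl)-4-methyl-5,6-dihydro-2H-pyran-2-one
Product: 8 (1S,4R)-5,8,8-trimethyl-2-oxabicyclo[2.2.2]oct-5-en-3-one, via open-chain tertiary carbocation 6 (not isolated), via bicyclic tertiary carbocation 7 (not isolated)
Conditions: TfOH (0.3 equiv), HFIP (0.05 M), 0 °C → 25 °C (keep below 30 °C)
Reagents that add atoms: none
Why: Proposed new method: ionisation of the tertiary carbinol (a hydrated ψ-end) gives the same C1 carbocation 6 that the ε-cyclase makes by protonation, the C5=C6 π-bond (α-carbon of the β-methyl enoate) attacks it to close C1–C6, and the tertiary C5 cation 7 loses H-4 to give the ε-type C4=C5 alkene because the β-type C5=C6 alkene would sit at a bridgehead (Bredt), while the lactone tether allows bonding only on the face that makes C3–O and C6–C7 cis, so the existing carbinol centre (R in 5, S in 8 by CIP priorities only) fixes C6 as R; the closest known reactions are the acid cyclisation of geranic acid and its esters to α-cyclogeranates (enoate α-carbon attacking a tertiary cation), the pseudoionone to α-ionone cyclisation, and π-route closures of 2-(cyclohex-3-enyl)ethyl cations to bicyclo[2.2.2]octyl systems.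

Step 4
Reactants: 8 (1S,4R)-5,8,8-trimethyl-2-oxabicyclo[2.2.2]oct-5-en-3-one
Product: 9 (1S,4R)-5,8,8-trimethyl-2-oxabicyclo[2.2.2]oct-5-en-3-ol (anomer mixture; ring-chain tautomer of cis-3-hydroxy-α-cyclocitral)
Conditions: DIBAL-H (1.1 equiv), CH2Cl2, −78 °C; aq. Rochelle salt
Reagents that add atoms: none
Why: Partial reduction of a lactone to the lactol with DIBAL-H, the tetrahedral aluminium hemiacetal being stable at −78 °C so the diol is not formed; the bridgehead α-carbon cannot enolise, both ring stereocentres are untouched, and the new hemiacetal carbon is an inconsequential anomer mixture.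

Step 5
Reactants: 9 (1S,4R)-5,8,8-trimethyl-2-oxabicyclo[2.2.2]oct-5-en-3-ol; 10 1-(triphenylphosphoranylidene)propan-2-one
Product: 11 (3E)-4-[(1R,4S)-4-hydroxy-2,6,6-trimethylcyclohex-2-en-1-yl]but-3-en-2-one [(3S,6R)-3-hydroxy-α-ionone]
Conditions: 10 (1.5 equiv), toluene, 80 °C
Reagents that add atoms: 1-(triphenylphosphoranylidene)propan-2-one (10), CC(=O)C=P(c1ccccc1)(c1ccccc1)c1ccccc1
Why: Wittig olefination of the lactol through its open hydroxy-aldehyde tautomer with a carbonyl-stabilised ylide, which gives the (E)-enone and, being neutral, should not epimerise C6, move the C4=C5 bond into conjugation or eliminate the C3 hydroxyl.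

Step 6
Reactants: 11 (3S,6R)-3-hydroxy-α-ionone; 12 vinylmagnesium bromide
Product: 13 (1E)-1-[(1R,4S)-4-hydroxy-2,6,6-trimethylcyclohex-2-en-1-yl]-3-methylpenta-1,4-dien-3-ol (3RS)
Conditions: vinylMgBr (3 equiv), THF, −20 → 0 °C; H2O/aq. NH4Cl
Reagents that add atoms: vinylmagnesium bromide (12), C=C[Mg]Br
Why: 1,2-Grignard addition to the methyl ketone (classical vinyl-ionol synthesis; one equivalent is spent on the C3 hydroxyl); the new tertiary carbinol centre forms unselectively and is destroyed in step 7.

Step 7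
Reactants: 13 the vinyl carbinol; 14 triphenylphosphine hydrobromide
Product: 15 [(2E,4E)-5-[(1R,4S)-4-hydroxy-2,6,6-trimethylcyclohex-2-en-1-yl]-3-methylpenta-2,4-dien-1-yl]triphenylphosphonium bromide
Conditions: PPh3·HBr (1.0 equiv), MeOH, 0 → 20 °C; crystallise (EtOAc)
Reagents that add atoms: triphenylphosphine hydrobromide (14), [PH+](c1ccccc1)(c1ccccc1)c1ccccc1.[Br-]
Why: SN1′ allylic transposition with PPh3·HBr (the industrial C15 Wittig-salt synthesis): the doubly allylic tertiary carbinol ionises to a pentadienyl cation that PPh3 captures at the unhindered terminus much faster than the secondary allylic C3–OH can ionise, and the single equivalent of acid is consumed as the salt forms; C3 and C6 are untouched and the new C9=C10 bond is mainly E (9Z salt removed by crystallisation).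

Step 8
Reactants: 15 the C15 phosphonium bromide; 16 (2E,4E,6E)-2,7-dimethylocta-2,4,6-trienedial
Product: 18 (2E,4E,6E,8E,10E,12E)-13-[(1R,4S)-4-hydroxy-2,6,6-trimethylcyclohex-2-en-1-yl]-2,7,11-trimethyltrideca-2,4,6,8,10,12-hexaenal [(3S,6R)-3-hydroxy-12′-apo-ε-caroten-12′-al], via C15 phosphorus ylide 17 (not isolated)
Conditions: 16 (2.5 equiv, excess recovered), NaOMe (1.1 equiv, slow addition), CH2Cl2/MeOH, −10 → 20 °C
Reagents that add atoms: (2E,4E,6E)-2,7-dimethylocta-2,4,6-trienedial (16), O=C/C(C)=C/C=C/C=C(\C)C=O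
Why: Wittig olefination of the semi-stabilised allylic ylide with an excess of the symmetrical dialdehyde, mono-selective because the product polyenal is less electrophilic than 16; it forms C11=C12 (mainly E, residual Z isomers are equilibrated after step 11) and touches no stereocentre.

Step 9
Reactants: 19 1-chloro-3-methylbut-2-ene (prenyl chloride)
Product: 20 (2E)-4-chloro-2-methylbut-2-enal
Conditions: SeO2 (1.0 equiv), 1,4-dioxane, 80 °C
Reagents that add atoms: selenium dioxide, O=[Se]=O
Why: Riley allylic oxidation: SeO2 attacks the (E)-methyl group of the trisubstituted alkene by ene reaction and [2,3]-sigmatropic shift and carries it to the (E)-enal.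

Step 10
Reactants: 20 (2E)-4-chloro-2-methylbut-2-enal; 21 triphenylphosphine
Product: 22 [(2E)-3-methyl-4-oxobut-2-en-1-yl]triphenylphosphonium chloride
Conditions: PPh3 (1.0 equiv), toluene, 20 → 50 °C (salt precipitates)
Reagents that add atoms: triphenylphosphine (21), P(c1ccccc1)(c1ccccc1)c1ccccc1
Why: SN2 quaternisation of triphenylphosphine by the primary allylic chloride, with retention of the E enal geometry.

Step 11
Reactants: 18 (3S,6R)-3-hydroxy-12′-apo-ε-caroten-12′-al; 22 the C5 phosphonium chloride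
Product: 24 (2E,4E,6E,8E,10E,12E,14E,16E)-17-[(1R,4S)-4-hydroxy-2,6,6-trimethylcyclohex-2-en-1-yl]-2,6,11,15-tetramethylheptadeca-2,4,6,8,10,12,14,16-octaenal [(3S,6R)-3-hydroxy-8′-apo-ε-caroten-8′-al, CNP0265614.2], via C5 formyl ylide 23 (not isolated)
Conditions: 22 (1.3 equiv), NaOMe (1.3 equiv, slow addition), CH2Cl2/MeOH, 0 → 20 °C; then n-heptane, reflux 3 h (Z → E), crystallise
Reagents that add atoms: [(2E)-3-methyl-4-oxobut-2-en-1-yl]triphenylphosphonium chloride (22), O=C/C(C)=C/C[P+](c1ccccc1)(c1ccccc1)c1ccccc1.[Cl-]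
Why: Wittig olefination with the vinylogous formyl-stabilised C5 ylide (the industrial C5 extension of apocarotenals), forming C11′=C12′ mainly E; brief heating equilibrates residual Z isomers to the crystalline all-E aldehyde and no stereocentre is touched.

## Compound list

1 | 4,6-dimethyl-2H-pyran-2-one | CC1=CC(=O)OC(C)=C1 | starting material
2 | acetone | CC(C)=O | starting material
3 | 6-lithiomethyl-4-methyl-2-pyranone (delocalised trienolate) | [Li]CC1=CC(C)=CC(=O)O1 | intermediate (not isolated)
4 | 6-(2-hydroxy-2-methylpropyl)-4-methyl-2H-pyran-2-one | CC1=CC(=O)OC(CC(C)(C)O)=C1 | intermediate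
5 | (6R)-6-(2-hydroxy-2-methylpropyl)-4-methyl-5,6-dihydro-2H-pyran-2-one | CC1=CC(=O)O[C@@H](CC(C)(C)O)C1 | intermediate
6 | open-chain tertiary carbocation (C1 cation of the lactone) | CC1=CC(=O)O[C@@H](C[C+](C)C)C1 | intermediate (not isolated)
7 | bicyclic tertiary carbocation (C5 cation after C1–C6 closure) | C[C+]1C[C@@H]2CC(C)(C)[C@H]1C(=O)O2 | intermediate (not isolated)
8 | (1S,4R)-5,8,8-trimethyl-2-oxabicyclo[2.2.2]oct-5-en-3-one | CC1=C[C@@H]2CC(C)(C)[C@H]1C(=O)O2 | intermediate
9 | (1S,4R)-5,8,8-trimethyl-2-oxabicyclo[2.2.2]oct-5-en-3-ol (anomer mixture) | CC1=C[C@@H]2CC(C)(C)[C@H]1C(O)O2 | intermediate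
10 | 1-(triphenylphosphoranylidene)propan-2-one | CC(=O)C=P(c1ccccc1)(c1ccccc1)c1ccccc1 | starting material
11 | (3E)-4-[(1R,4S)-4-hydroxy-2,6,6-trimethylcyclohex-2-en-1-yl]but-3-en-2-one | CC1=C[C@@H](O)CC(C)(C)[C@H]1/C=C/C(C)=O | intermediate
12 | vinylmagnesium bromide | C=C[Mg]Br | starting material
13 | (1E)-1-[(1R,4S)-4-hydroxy-2,6,6-trimethylcyclohex-2-en-1-yl]-3-methylpenta-1,4-dien-3-ol (3RS) | CC1=C[C@@H](O)CC(C)(C)[C@H]1/C=C/C(C)(O)C=C | intermediate
14 | triphenylphosphine hydrobromide | [PH+](c1ccccc1)(c1ccccc1)c1ccccc1.[Br-] | starting material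
15 | [(2E,4E)-5-[(1R,4S)-4-hydroxy-2,6,6-trimethylcyclohex-2-en-1-yl]-3-methylpenta-2,4-dien-1-yl]triphenylphosphonium bromide | CC1=C[C@@H](O)CC(C)(C)[C@H]1/C=C/C(C)=C/C[P+](c1ccccc1)(c1ccccc1)c1ccccc1.[Br-] | intermediate
16 | (2E,4E,6E)-2,7-dimethylocta-2,4,6-trienedial | O=C/C(C)=C/C=C/C=C(\C)C=O | starting material
17 | C15 phosphorus ylide derived from 15 | CC1=C[C@@H](O)CC(C)(C)[C@H]1/C=C/C(C)=C/C=P(c1ccccc1)(c1ccccc1)c1ccccc1 | intermediate (not isolated)
18 | (3S,6R)-3-hydroxy-12′-apo-ε-caroten-12′-al | CC1=C[C@@H](O)CC(C)(C)[C@H]1/C=C/C(C)=C/C=C/C(C)=C/C=C/C=C(\C)C=O | intermediate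
19 | 1-chloro-3-methylbut-2-ene | CC(C)=CCCl | starting material
20 | (2E)-4-chloro-2-methylbut-2-enal | O=C/C(C)=C/CCl | intermediate
21 | triphenylphosphine | P(c1ccccc1)(c1ccccc1)c1ccccc1 | starting material
22 | [(2E)-3-methyl-4-oxobut-2-en-1-yl]triphenylphosphonium chloride | O=C/C(C)=C/C[P+](c1ccccc1)(c1ccccc1)c1ccccc1.[Cl-] | intermediate
23 | C5 formyl ylide derived from 22 | O=C/C(C)=C/C=P(c1ccccc1)(c1ccccc1)c1ccccc1 | intermediate (not isolated)
24 | (3S,6R)-3-hydroxy-8′-apo-ε-caroten-8′-al | CC1=C[C@@H](O)CC(C)(C)[C@H]1/C=C/C(C)=C/C=C/C(C)=C/C=C/C=C(C)/C=C/C=C(\C)C=O | target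

## Step count and risk

Total step count: 11. Longest linear sequence: 9 (steps 1–8 and 11; steps 9–10 prepare the C5 salt).

Steps most likely to fail:

**Step 3 (key cyclisation).** The enoate α-carbon is a weak π-nucleophile and must react through a boat-like transition state. The cation can instead lose a proton to the isobutenyl isomer, whose allylic lactone C–O bond can ionise, or be held as a dioxanylium ion by the lactone carbonyl.

Fallback: it sets out from 5 and comes back at 11. The lactone is first opened and the ring is then closed in the open chain, where the Z geometry of C5=C6 inherited from the lactone is used to obtain the cis ring.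
- DIBAL-H reduction of 5 gives the lactol (6R)-6-(2-hydroxy-2-methylpropyl)-4-methyl-5,6-dihydro-2H-pyran-2-ol F1.
- Wittig reaction with 10 gives (3E,5Z,8R)-8,10-dihydroxy-6,10-dimethylundeca-3,5-dien-2-one F2.
- Ac2O/pyridine acetylates only the secondary hydroxyl to give (4R,6Z,8E)-2-hydroxy-2,6-dimethyl-10-oxoundeca-6,8-dien-4-yl acetate F3.
- 85% H3PO4 at 0–20 °C ionises the tertiary carbinol and effects the classical pseudoionone-type closure. In the chair transition state the acetoxy group is equatorial and C7 axial (Z-alkene), which should give (3S,6R)-3-acetoxy-α-ionone F4.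
- K2CO3/MeOH then gives 11.

**Step 2 (asymmetric hydrogenation).** The substrate carries a larger, hydroxylated 6-substituent than the known 4,6-dimethyl case, so the ee may drop or the second C=C may be reduced.

Fallback: it sets out from 4 and comes back at 5, replacing asymmetric catalysis by a classical resolution.
- 4 is hydrogenated with a racemic Ru–BINAP catalyst to racemic 6-(2-hydroxy-2-methylpropyl)-4-methyl-5,6-dihydro-2H-pyran-2-one F5.
- LiOH opens the lactone, and salt metathesis with 1-phenylethylammonium chloride followed by fractional crystallisation gives 1-phenylethylammonium (2Z,5R)-5,7-dihydroxy-3,7-dimethyloct-2-enoate F6 (the amine antipode is chosen so that the 5R salt crystallises).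
- Acidification to pH 3 at 0 °C lets the (Z)-δ-hydroxy acid relactonise spontaneously to 5.

**Step 5 (Wittig on the bridged lactol).** The aldehyde is hindered and the keto-ylide is weakly nucleophilic. Prolonged heating risks enolisation at C6, giving the conjugated β-isomer or loss of the C3 hydroxyl to safranal.

Fallback: it sets out from 9 and comes back at 15, building C15 directly from C10 + C5 at low temperature and bypassing 11 and 13.
- Horner–Wadsworth–Emmons reaction of 9 with the lithium anion of commercial triethyl 3-methyl-4-phosphonocrotonate (THF, −78 → 0 °C) gives ethyl (2E,4E)-5-[(1R,4S)-4-hydroxy-2,6,6-trimethylcyclohex-2-en-1-yl]-3-methylpenta-2,4-dienoate F7.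
- DIBAL-H reduces it to (2E,4E)-5-[(1R,4S)-4-hydroxy-2,6,6-trimethylcyclohex-2-en-1-yl]-3-methylpenta-2,4-dien-1-ol F8.
- PPh3·HBr in MeOH at 0 °C converts this primary dienylic alcohol into 15.

## Further compounds

F1 | step 3 | (6R)-6-(2-hydroxy-2-methylpropyl)-4-methyl-5,6-dihydro-2H-pyran-2-ol (anomer mixture) | CC1=CC(O)O[C@@H](CC(C)(C)O)C1
F2 | step 3 | (3E,5Z,8R)-8,10-dihydroxy-6,10-dimethylundeca-3,5-dien-2-one | CC(=O)/C=C/C=C(C)\C[C@@H](O)CC(C)(C)O
F3 | step 3 | (4R,6Z,8E)-2-hydroxy-2,6-dimethyl-10-oxoundeca-6,8-dien-4-yl acetate | CC(=O)/C=C/C=C(C)\C[C@@H](OC(C)=O)CC(C)(C)O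
F4 | step 3 | (1S,4R)-3,5,5-trimethyl-4-[(1E)-3-oxobut-1-en-1-yl]cyclohex-2-en-1-yl acetate [(3S,6R)-3-acetoxy-α-ionone] | CC1=C[C@@H](OC(C)=O)CC(C)(C)[C@H]1/C=C/C(C)=O
F5 | step 2 | racemic 6-(2-hydroxy-2-methylpropyl)-4-methyl-5,6-dihydro-2H-pyran-2-one | CC1=CC(=O)OC(CC(C)(C)O)C1
F6 | step 2 | 1-phenylethylammonium (2Z,5R)-5,7-dihydroxy-3,7-dimethyloct-2-enoate (single amine enantiomer, its configuration not encoded in the SMILES) | [O-]C(=O)/C=C(C)\C[C@@H](O)CC(C)(C)O.CC([NH3+])c1ccccc1
F7 | step 5 | ethyl (2E,4E)-5-[(1R,4S)-4-hydroxy-2,6,6-trimethylcyclohex-2-en-1-yl]-3-methylpenta-2,4-dienoate | CC1=C[C@@H](O)CC(C)(C)[C@H]1/C=C/C(C)=C/C(=O)OCC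
F8 | step 5 | (2E,4E)-5-[(1R,4S)-4-hydroxy-2,6,6-trimethylcyclohex-2-en-1-yl]-3-methylpenta-2,4-dien-1-ol | CC1=C[C@@H](O)CC(C)(C)[C@H]1/C=C/C(C)=C/CO
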